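**Plan**

- ent-Kaurane numbering is used: ring A = C1–C5/C10; γ-lactone C6(=O)–O–C19; spiro δ-lactone C7(=O)–O–C20 on C10; ring C = C8/C9/C11–C14; ring D = C8/C15/C16/C13/C14.
- Cuts, last to first: O–Si and C16=C17, then C8–C15 and C8–C14 together. C8 is a quaternary carbon between the lactone carbonyl C7 and the ketone C15 (a β-keto ester carbon), and C13 lies 1,3 to C15, so ring D maps onto a symmetric 3-substituted cyclobutanone (C13–C14–C15–C16) that a tethered diazo carbon C8 opens.
- Earlier cuts: cyclobutanone to the C13=C14 alkene plus dichloroketene; C11–C12 (allylboration); C9–C11 (conjugate addition to the C8=C9 spiro lactone); C9–C10 (C10 radical from the C10/C20 oxirane plus an acrylate); C5–C6 and C4–C18 (conjugate methylation and orthoformate trapping of an enone).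
- Forward: ring A cyclohexanone, then the cis-fused C6/C19 lactol ether, the spiro δ-lactone on C10, the C9 side chain with O on C11, the cyclobutanone, rings C and D closed in one step (four-membered ring expanded to ring D), and last the C17 methylene.
- Stereochemistry: C4 from a catalytic asymmetric conjugate addition; C5 by equilibration to the cis-fused acetal; C10 and C9 by substrate control; C11 by catalyst-controlled allylboration; C8 and C13 in the ring expansion.

Key step: step 17

Remark: centres that are destroyed later or set only in a later step (acetal carbon C6 in 9–13, oxirane carbon in 10, carbinol C15 in 24–26, C5 in 7 and 8, C8 in 15 and 25, C13 in 22) are carried as mixtures and left open in the SMILES.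

**Route**

Step 1
Reactants: 1 3-ethoxycyclohex-2-en-1-one; 2 tributyl[(benzyloxy)methyl]stannane
Product: 4 3-[(benzyloxy)methyl]cyclohex-2-en-1-one, via carbinol 3 (not isolated)
Conditions: 2, n-BuLi, THF, −78 °C; then 1, −78 °C; then 1 M HCl, 0 °C → rt
Reagents that add atoms: water O
Why: Tin–lithium exchange gives the alkoxymethyllithium, which adds 1,2 to the vinylogous ester, and acid hydrolysis of the enol ether with loss of the tertiary hydroxyl transposes the enone (Stork–Danheiser alkylative transposition) without forming a stereocentre.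

Step 2
Reactants: 4 3-[(benzyloxy)methyl]cyclohex-2-en-1-one
Product: 6 (3R)-3-[(benzyloxy)methyl]-3-methyl-1-(trimethylsilyloxy)cyclohex-1-ene, via aluminium enolate 5 (not isolated)
Conditions: AlMe3, Cu(O2CC4H3S) (2 mol %), BINOL-derived N,N-bis(1-phenylethyl)phosphoramidite (4 mol %), Et2O, −30 °C; then TMSOTf, THF, −30 → 0 °C
Reagents that add atoms: trimethylaluminium C[Al](C)C; trimethylsilyl triflate C[Si](C)(C)OS(=O)(=O)C(F)(F)F
Why: Copper-catalysed asymmetric conjugate addition of methyl to the β,β-disubstituted enone sets the quaternary centre C4 under control of the phosphoramidite (the ligand antipode that gives 4R is used), and silylation of the regio-defined aluminium enolate keeps the enol double bond toward C5.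

Step 3
Reactants: 6 (3R)-3-[(benzyloxy)methyl]-3-methyl-1-(trimethylsilyloxy)cyclohex-1-ene
Product: 7 (3R)-3-[(benzyloxy)methyl]-2-(dimethoxymethyl)-3-methylcyclohexan-1-one (C2 epimers)
Conditions: HC(OMe)3, TMSOTf (10 mol %), CH2Cl2, −78 °C
Reagents that add atoms: trimethyl orthoformate COC(OC)OC
Why: Mukaiyama-type alkylation of the silyl enol ether by the dimethoxycarbenium ion places C6 on C5 regiospecifically at the aldehyde oxidation level, and the C5 configuration is left open because step 4 corrects it.

Step 4
Reactants: 7 (3R)-3-[(benzyloxy)methyl]-2-(dimethoxymethyl)-3-methylcyclohexan-1-one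
Product: 9 cis-fused keto lactol methyl ether (3aR,7aS)-1-methoxy-3a-methylhexahydro-2-benzofuran-7(1H)-one, via hydroxy ketone 8 (not isolated)
Conditions: H2 (1 atm), Pd/C, MeOH, rt; filter; then PPTS (10 mol %), MeOH, rt
Reagents that add atoms: none
Why: Hydrogenolysis frees the C19 hydroxyl and acid-catalysed transacetalisation closes the five-membered mixed acetal, which can only be cis-fused, while C5 (α to the ketone) equilibrates through the enol so that the material funnels to the isomer with C6 cis to C19 and H5 cis to the C4 methyl.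

Step 5
Reactants: 9 cis-fused keto lactol methyl ether
Product: 10 spiro-oxirane on C10 (C10/C20 epoxide)
Conditions: Me3S+ I−, KOt-Bu, DMSO–THF, 0 °C → rt
Reagents that add atoms: trimethylsulfonium iodide C[S+](C)C.[I-]
Why: Corey–Chaykovsky methylene transfer from dimethylsulfonium methylide converts the ketone into the oxirane, and the configuration of the spiro carbon does not matter because C10 becomes a planar radical in step 6.

Step 6
Reactants: 10 spiro-oxirane on C10; 11 2,2,2-trifluoroethyl acrylate
Product: 13 spiro δ-lactone lactol ether, via hydroxy ester 12 (not isolated)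
Conditions: Cp2TiCl2 (20 mol %), Zn, 2,4,6-collidinium chloride, THF, rt
Reagents that add atoms: none
Why: Cp2TiCl (trivalent titanium) opens the oxirane by electron transfer to the tertiary C10 radical, which adds to the acrylate (reductive epoxide–acrylate coupling of the Nugent–RajanBabu type) on the convex face anti to the acetal ring so that C9 is trans and C20 cis to C6, and the C20 alkoxide closes the δ-lactone on the activated ester.

Step 7
Reactants: 13 spiro δ-lactone lactol ether
Product: 14 spiro bis-lactone
Conditions: CrO3, H2SO4, H2O, acetone, 0 °C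
Reagents that add atoms: water O
Why: Jones oxidation hydrolyses the methyl acetal to the lactol and oxidises it to the γ-lactone C6(=O)–O–C19 without touching the δ-lactone or any stereocentre.

Step 8
Reactants: 14 spiro bis-lactone
Product: 16 8,9-didehydro spiro bis-lactone, via selenide 15 (not isolated)
Conditions: LiHMDS, THF, −78 °C; PhSeBr; then 30% H2O2, pyridine, CH2Cl2, 0 °C → rt
Reagents that add atoms: none
Why: Kinetic enolisation should occur at the unhindered C8 methylene of the δ-lactone and not at C5–H (a methine between two quaternary carbons), and selenenylation followed by selenoxide syn-elimination toward C9 gives the C8=C9 lactone.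

Step 9
Reactants: 16 8,9-didehydro spiro bis-lactone
Product: 18 9-vinyl spiro bis-lactone, via ketene acetal 17 (not isolated)
Conditions: CH2=CHMgBr, CuBr·SMe2 (20 mol %), TMSCl, THF, −78 → −40 °C; then aq NH4Cl
Reagents that add atoms: vinylmagnesium bromide C=C[Mg]Br
Why: Copper-catalysed conjugate addition accelerated by TMSCl delivers vinyl to C9 on the lactone face anti to the bulkier C5 branch of spiro carbon C10 (syn to C1), which sets C9 with H9 on the side of C5.

Step 10
Reactants: 18 9-vinyl spiro bis-lactone
Product: 19 C11 aldehyde (9-formyl spiro bis-lactone)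
Conditions: O3, CH2Cl2–MeOH, −78 °C; then Me2S, −78 °C → rt
Reagents that add atoms: ozone [O-][O+]=O
Why: Ozonolysis with reductive work-up cleaves the only C=C bond to the aldehyde under neutral conditions that should not epimerise C9.

Step 11
Reactants: 19 C11 aldehyde
Product: 20 (11R)-homoallylic alcohol
Conditions: allylB(pin), (R)-TRIP (5 mol %), toluene, −30 °C
Reagents that add atoms: allylboronic acid pinacol ester C=CCB1OC(C)(C)C(C)(C)O1
Why: Chiral phosphoric acid-catalysed allylboration through a chair six-membered transition state adds allyl to the Re face of the aldehyde under catalyst control (the catalyst enantiomer is chosen for this face) to give 11R and tolerates both lactones.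

Step 12
Reactants: 20 (11R)-homoallylic alcohol
Product: 21 11-O-TBS homoallylic ether
Conditions: TBSOTf, 2,6-lutidine, CH2Cl2, −78 → 0 °C
Reagents that add atoms: tert-butyldimethylsilyl triflate CC(C)(C)[Si](C)(C)OS(=O)(=O)C(F)(F)F
Why: Silylation protects the hindered secondary C11 hydroxyl as an ether that is stable to the enolate, reduction and Lewis-acid steps that follow.

Step 13
Reactants: 21 11-O-TBS homoallylic ether
Product: 23 3-substituted cyclobutanone, via dichlorocyclobutanone 22 (not isolated)
Conditions: Cl3CCOCl, Zn–Cu couple, Et2O–DME, rt; filter; then Zn, AcOH, rt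
Reagents that add atoms: trichloroacetyl chloride ClC(Cl)(Cl)C(Cl)=O
Why: [2+2] cycloaddition of dichloroketene to the terminal alkene joins the ketene carbonyl carbon (C15) to the CH2 terminus and the CCl2 carbon to C13, and reductive dechlorination gives the symmetric cyclobutanone in which C13 is not yet a stereocentre.

Step 14
Reactants: 23 3-substituted cyclobutanone
Product: 24 cyclobutanol (cis/trans mixture)
Conditions: NaBH4, MeOH–THF, −20 → 0 °C
Reagents that add atoms: none
Why: Borohydride reduces the strained ketone chemoselectively beside both lactones and so removes the only other readily enolised position before the diazo transfer, the carbinol configuration being irrelevant.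

Step 15
Reactants: 24 cyclobutanol
Product: 26 α-diazo δ-lactone cyclobutanol, via trifluoroacetyl lactone 25 (not isolated)
Conditions: LiHMDS (2.3 equiv), THF, −78 °C; CF3CO2CH2CF3; then MsN3, Et3N, H2O, MeCN, rt
Reagents that add atoms: methanesulfonyl azide CS(=O)(=O)N=[N+]=[N-]
Why: Detrifluoroacetylative diazo transfer (Regitz type) activates C8 as its trifluoroacetyl derivative, formed at the unhindered δ-lactone methylene, and transfers N2 with loss of the acyl group, while the trifluoroacetate on the cyclobutanol is hydrolysed by the aqueous amine.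

Step 16
Reactants: 26 α-diazo δ-lactone cyclobutanol
Product: 27 α-diazo δ-lactone cyclobutanone
Conditions: Dess–Martin periodinane, NaHCO3, CH2Cl2, 0 °C → rt
Reagents that add atoms: none
Why: Dess–Martin oxidation under buffered, non-acidic conditions returns the cyclobutanone without touching the acceptor-substituted diazo group.

Step 17
Reactants: 27 α-diazo δ-lactone cyclobutanone
Product: 29 11-O-TBS-17-nor-ludongnin A (C16 methylene; rings C and D closed), via diazonium betaine 28 (not isolated)
Conditions: Sc(OTf)3 (10 mol %), CH2Cl2, −78 → 0 °C, 0.005 M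
Reagents that add atoms: none
Why: Sc(OTf)3 activates the strained cyclobutanone C15=O, the nucleophilic diazo carbon C8 adds to it through a seven-membered transition state (7-exo-trig at the carbonyl, giving a bicyclo[4.1.1]octane betaine), and one of the two equivalent cyclobutane CH2 groups (C14) then migrates from C15 to C8 anti to the departing N2, which contracts the transient seven-membered ring to six-membered ring C and expands the four-membered ring to cyclopentanone ring D (C8, C15, C16, C13, C14). The closest known reaction type is the Lewis-acid-catalysed homologation of cyclobutanones with α-alkyl-α-diazo esters (Tiffeneau–Demjanov / Büchner–Curtius–Schlotterbeck ring expansion), which gives α-quaternary β-keto esters, together with its intramolecular variants that give bridged ketones. C8 is controlled by the lactone face on which C15 bonds: the tether starts at C11 on C9 and the C5 branch of spiro carbon C10 shields the other face, so C15 should bond cis to C11, and the 1,2-shift, which inverts C8, then leaves C14 cis to C11 and C15 cis to H9 as in the target, while C13 becomes a stereocentre fixed by the bridge. The step needs C–C bond formation to outrun the 1,2-hydride shift of C9–H and oxirane closure of the betaine, which the release of cyclobutanone ring strain, the low temperature and the intramolecular delivery should secure, and migration regiochemistry is no issue because C14 and C16 are constitutionally equivalent in 27.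

Step 18
Reactants: 29 11-O-TBS-17-nor-ludongnin A
Product: 30 11-O-TBS-ludongnin A
Conditions: (CH2O)n, N-methylanilinium trifluoroacetate, THF, reflux
Reagents that add atoms: formaldehyde (as paraformaldehyde) C=O
Why: Mannich-type α-methylenation takes place at C16, the only enolisable position of the C15 ketone because C8 is quaternary, and elimination can only give the exocyclic C16=C17 alkene because C13 is a bridgehead.

Step 19
Reactants: 30 11-O-TBS-ludongnin A
Product: 31 ludongnin A
Conditions: HF·pyridine, pyridine, THF, 0 °C → rt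
Reagents that add atoms: none
Why: Buffered fluoride desilylation frees the C11 hydroxyl without adding to the enone or opening the lactones.

**Compound list**

1 | 3-ethoxycyclohex-2-en-1-one | CCOC1=CC(=O)CCC1 | starting material
2 | tributyl[(benzyloxy)methyl]stannane | CCCC[Sn](CCCC)(CCCC)COCc1ccccc1 | starting material
3 | 1-[(benzyloxy)methyl]-3-ethoxycyclohex-2-en-1-ol (racemic, present as lithium alkoxide) | CCOC1=CC(O)(COCc2ccccc2)CCC1 | intermediate
4 | 3-[(benzyloxy)methyl]cyclohex-2-en-1-one | O=C1C=C(COCc2ccccc2)CCC1 | intermediate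
5 | dimethylaluminium enolate of (3R)-3-[(benzyloxy)methyl]-3-methylcyclohexanone (enol double bond toward the quaternary carbon) | C[Al](C)OC1=C[C@](C)(COCc2ccccc2)CCC1 | intermediate
6 | (3R)-3-[(benzyloxy)methyl]-3-methyl-1-(trimethylsilyloxy)cyclohex-1-ene | C[Si](C)(C)OC1=C[C@](C)(COCc2ccccc2)CCC1 | intermediate
7 | (3R)-3-[(benzyloxy)methyl]-2-(dimethoxymethyl)-3-methylcyclohexan-1-one, both C2 epimers | O=C1CCC[C@@](C)(COCc2ccccc2)C1C(OC)OC | intermediate
8 | (3R)-2-(dimethoxymethyl)-3-(hydroxymethyl)-3-methylcyclohexan-1-one, both C2 epimers | O=C1CCC[C@@](C)(CO)C1C(OC)OC | intermediate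
9 | (3aR,7aS)-1-methoxy-3a-methylhexahydro-2-benzofuran-7(1H)-one, cis-fused, both acetal epimers (C4, C5 as in 31; ketone at C10) | O=C1CCC[C@@]2(C)COC(OC)[C@H]21 | intermediate
10 | spiro-oxirane of 9 at the former ketone carbon (C10/C20 epoxide, both epoxide epimers; C4, C5 as in 31) | C1OC12CCC[C@@]3(C)COC(OC)[C@H]32 | intermediate
11 | 2,2,2-trifluoroethyl acrylate | C=CC(=O)OCC(F)(F)F | starting material
12 | 2,2,2-trifluoroethyl 3-[C10]-propanoate hydroxy ester: C10 quaternary with CH2OH (C20, cis to C6) and CH2CH2CO2CH2CF3 (C9, trans to C6) on the bicyclic lactol ether | FC(F)(F)COC(=O)CC[C@@]1(CCC[C@@]2(C)COC(OC)[C@H]21)CO | intermediate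
13 | spiro δ-lactone (C7/C20) on the cis-fused lactol methyl ether; C4, C5, C10 as in 31 | O=C1CC[C@@]2(CCC[C@@]3(C)COC(OC)[C@H]32)CO1 | intermediate
14 | spiro bis-lactone: γ-lactone C6(=O)–O–C19 and δ-lactone C7(=O)–O–C20; C4, C5, C10 as in 31 | O=C1CC[C@@]2(CCC[C@@]3(C)COC(=O)[C@H]32)CO1 | intermediate
15 | 8-(phenylselanyl) derivative of 14 (C8 epimers) | O=C1C([Se]c4ccccc4)C[C@@]2(CCC[C@@]3(C)COC(=O)[C@H]32)CO1 | intermediate
16 | 8,9-didehydro spiro bis-lactone | O=C1C=C[C@@]2(CCC[C@@]3(C)COC(=O)[C@H]32)CO1 | intermediate
17 | trimethylsilyl ketene acetal of the 9-vinyl δ-lactone (C7(OTMS)=C8) | C=C[C@H]2[C@@]1(CCC[C@@]3(C)COC(=O)[C@H]31)COC(O[Si](C)(C)C)=C2 | intermediate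
18 | 9-vinyl spiro bis-lactone; vinyl on C9 cis to C1, H9 cis to C5 (C9 as in 31) | C=C[C@H]2[C@@]1(CCC[C@@]3(C)COC(=O)[C@H]31)COC(=O)C2 | intermediate
19 | 9-formyl spiro bis-lactone (C11 aldehyde) | O=C[C@H]2[C@@]1(CCC[C@@]3(C)COC(=O)[C@H]31)COC(=O)C2 | intermediate
20 | (11R)-homoallylic alcohol: C9–CH(OH)–CH2–CH=CH2 | C=CC[C@@H](O)[C@H]2[C@@]1(CCC[C@@]3(C)COC(=O)[C@H]31)COC(=O)C2 | intermediate
21 | 11-O-tert-butyldimethylsilyl ether of 20 | C=CC[C@@H](O[Si](C)(C)C(C)(C)C)[C@H]2[C@@]1(CCC[C@@]3(C)COC(=O)[C@H]31)COC(=O)C2 | intermediate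
22 | 2,2-dichloro-3-substituted cyclobutanone from 21 (C13 epimers) | O=C1CC(C1(Cl)Cl)C[C@@H](O[Si](C)(C)C(C)(C)C)[C@H]2[C@@]1(CCC[C@@]3(C)COC(=O)[C@H]31)COC(=O)C2 | intermediate
23 | 3-substituted cyclobutanone (C13–C14–C15(=O)–C16) tethered through C12 and C11(OTBS) to C9 of the δ-lactone | O=C1CC(C1)C[C@@H](O[Si](C)(C)C(C)(C)C)[C@H]2[C@@]1(CCC[C@@]3(C)COC(=O)[C@H]31)COC(=O)C2 | intermediate
24 | cyclobutanol from 23 (cis/trans mixture) | OC1CC(C1)C[C@@H](O[Si](C)(C)C(C)(C)C)[C@H]2[C@@]1(CCC[C@@]3(C)COC(=O)[C@H]31)COC(=O)C2 | intermediate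
25 | 8-trifluoroacetyl δ-lactone with cyclobutyl trifluoroacetate (C8 epimers/enol) | FC(F)(F)C(=O)OC1CC(C1)C[C@@H](O[Si](C)(C)C(C)(C)C)[C@H]2[C@@]1(CCC[C@@]3(C)COC(=O)[C@H]31)COC(=O)C2C(=O)C(F)(F)F | intermediate
26 | 8-diazo δ-lactone with free cyclobutanol | OC1CC(C1)C[C@@H](O[Si](C)(C)C(C)(C)C)[C@H]2[C@@]1(CCC[C@@]3(C)COC(=O)[C@H]31)COC(=O)C2=[N+]=[N-] | intermediate
27 | 8-diazo δ-lactone with tethered cyclobutanone | O=C1CC(C1)C[C@@H](O[Si](C)(C)C(C)(C)C)[C@H]2[C@@]1(CCC[C@@]3(C)COC(=O)[C@H]31)COC(=O)C2=[N+]=[N-] | intermediate
28 | bicyclo[4.1.1]octane diazonium betaine (C8–C15 bond formed cis to C11; alkoxide on C15 bound to scandium; drawn as zwitterion) | [O-]C12CC(C1)C[C@@H](O[Si](C)(C)C(C)(C)C)[C@H]3[C@@]4(CCC[C@@]5(C)COC(=O)[C@H]54)COC(=O)C23[N+]#N | intermediate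
29 | 11-O-TBS-17-nor-ludongnin A: pentacyclic β-keto lactone with C16 as CH2; all ring stereocentres as in 31 | C1C(=O)[C@]23C[C@H]1C[C@@H](O[Si](C)(C)C(C)(C)C)[C@H]2[C@@]1(CCC[C@@]2(C)COC(=O)[C@H]21)COC3=O | intermediate
30 | 11-O-TBS-ludongnin A | C=C1C(=O)[C@]23C[C@H]1C[C@@H](O[Si](C)(C)C(C)(C)C)[C@H]2[C@@]1(CCC[C@@]2(C)COC(=O)[C@H]21)COC3=O | intermediate
31 | ludongnin A (4R,5R,8S,9S,10R,11R,13S in ent-kaurane numbering) | C=C1C(=O)[C@]23C[C@H]1C[C@@H](O)[C@H]2[C@@]1(CCC[C@@]2(C)COC(=O)[C@H]21)COC3=O | target

**Totals and risks**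

Total step count: 19. Longest linear sequence: 19 steps (from 1).

Steps most likely to fail:

1. Step 17. The diazo lactone may lose N2 by a 1,2-hydride shift from C9 to give the C8=C9 lactone, the betaine may close to the oxirane, or C15 may bond on the wrong lactone face and give the C8/C13 epimer. Fallback (sets out from 19, returns at 30): ring D is made directly five-membered by a vinyl-radical cyclisation. Aldehyde 19 is vinylated under catalyst control (divinylzinc, chiral amino-alcohol ligand) and silylated in the same flask to the C11 vinyl carbinol silyl ether F1. The lithium enolate of its δ-lactone is allylated at C8 to the 8-allyl lactone F2. Ring-closing metathesis with the second-generation Grubbs catalyst closes ring C as the C12=C13 cyclohexene F3. Angular alkylation of the enolate of F3 with propargyl bromide on the convex face should give the C8-quaternary propargyl lactone F4 with C14 cis to C11. Bu3SnH/AIBN adds a stannyl radical to the alkyne, and the C16 vinyl radical closes ring D 5-exo-trig onto C13 to give the vinylstannane F5. Protodestannylation (HCl, CH2Cl2) gives the 16-methylene compound F6. SeO2/t-BuOOH oxidises C15 to the allylic alcohol F7, and Dess–Martin oxidation gives 30.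

2. Step 6. The tertiary C10 radical may be reduced by a second Cp2TiCl before it meets the acrylate, or may add with poor facial selectivity. Fallback (sets out from 9, returns at 13): C10 is built by enolate chemistry. A Wittig reaction of 9 with Ph3P=CHOMe gives the enol ether F8. Mild hydrolysis (oxalic acid on wet silica) gives the C20 aldehyde F9. Base-catalysed Michael addition (KOt-Bu cat., methyl acrylate) of its enolate on the convex face gives the quaternary aldehyde ester F10. NaBH4 reduces the aldehyde, and the C20 alkoxide lactonises to 13.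

3. Step 9. Conjugate addition at the neopentyl β-carbon C9 may be slow, so that the Grignard reagent attacks a lactone carbonyl instead. Fallback (sets out from 16, returns at 19): Michael addition of nitromethane (DBU, MeCN) on the same face gives the 9-(nitromethyl) lactone F11, and a reductive Nef reaction (TiCl3, NH4OAc, aq THF) gives aldehyde 19 directly, which also makes step 10 unnecessary.

Further compounds
F1 | step 17 | 11-O-TBS vinyl carbinol: C9–CH(OTBS)–CH=CH2 on the spiro bis-lactone | C=C[C@@H](O[Si](C)(C)C(C)(C)C)[C@H]2[C@@]1(CCC[C@@]3(C)COC(=O)[C@H]31)COC(=O)C2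
F2 | step 17 | 8-allyl derivative of F1 (C8 epimers) | C=C[C@@H](O[Si](C)(C)C(C)(C)C)[C@H]2[C@@]1(CCC[C@@]3(C)COC(=O)[C@H]31)COC(=O)C2CC=C
F3 | step 17 | ring C cyclohexene (C12=C13) fused to the δ-lactone at C8–C9 (C8–H) | C1=C[C@@H](O[Si](C)(C)C(C)(C)C)[C@H]2[C@@]3(CCC[C@@]4(C)COC(=O)[C@H]43)COC(=O)C2C1
F4 | step 17 | 8-propargyl derivative of F3, C8 quaternary with C14 cis to C11 | C#CC[C@]23CC=C[C@@H](O[Si](C)(C)C(C)(C)C)[C@H]2[C@@]1(CCC[C@@]2(C)COC(=O)[C@H]21)COC3=O
F5 | step 17 | 17-(tributylstannyl) 16-methylene pentacycle with C15 as CH2 (alkene isomers) | CCCC[Sn](CCCC)(CCCC)C=C1C[C@]23C[C@H]1C[C@@H](O[Si](C)(C)C(C)(C)C)[C@H]2[C@@]1(CCC[C@@]2(C)COC(=O)[C@H]21)COC3=O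
F6 | step 17 | 15-deoxo-11-O-TBS-ludongnin A (C15 as CH2) | C=C1C[C@]23C[C@H]1C[C@@H](O[Si](C)(C)C(C)(C)C)[C@H]2[C@@]1(CCC[C@@]2(C)COC(=O)[C@H]21)COC3=O
F7 | step 17 | 15-hydroxy derivative of F6 (C15 epimers) | C=C1C(O)[C@]23C[C@H]1C[C@@H](O[Si](C)(C)C(C)(C)C)[C@H]2[C@@]1(CCC[C@@]2(C)COC(=O)[C@H]21)COC3=O
F8 | step 6 | methyl enol ether at C10=C20 of the bicyclic lactol ether | COC=C1CCC[C@@]2(C)COC(OC)[C@H]21
F9 | step 6 | C20 aldehyde on C10 (C10 epimers) | O=CC1CCC[C@@]2(C)COC(OC)[C@H]21
F10 | step 6 | methyl 3-(C10)-propanoate with C10 formyl (C9 chain trans to C6) | COC(=O)CC[C@@]1(CCC[C@@]2(C)COC(OC)[C@H]21)C=O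
F11 | step 9 | 9-(nitromethyl) spiro bis-lactone | [O-][N+](=O)C[C@H]2[C@@]1(CCC[C@@]3(C)COC(=O)[C@H]31)COC(=O)C2
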